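**Retrosynthetic overview**
1. Target 18 comes from bis-silyl ether 17 by fluoride removal of two aryl TBS groups.
2. Key late disconnection: the furan C5–aryl bond of 17, made by Suzuki coupling of bromofuran ester 11 (fragment A) with arylboronate 16 (fragment B).
3. Fragment A: ester C–O (Steglich, acid 8), prenyl C=C (cross-metathesis on an allyl group), carbinol C–C (Brown allylation, sets the R carbinol), C5–Br (directed lithiation of furan-3-carbaldehyde 1).
4. Fragment B: C–B (Miyaura borylation), O–Si (silylation), C–Br (HBr addition to 1,4-benzoquinone 12).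
5. No ring is built: the furan comes from 1 and the benzene ring is aromatised from 12 in step 5; the two rings are joined in step 8.

Assumption: (R)-2-methylbutanoic acid of high enantiomeric purity is purchased; allylmagnesium bromide and 2-methyl-2-butene are treated as reagents and given with SMILES at their steps.

The target is (R) at the carbinol carbon and (R) at the acyl α-carbon.

**Step 1**
Reactants: 1 furan-3-carbaldehyde
Product: 5 5-bromofuran-3-carbaldehyde, via lithium aminoalkoxide 2 (not isolated), via 5-lithiofuryl aminoalkoxide 3 (not isolated), via 5-bromofuryl aminoalkoxide 4 (not isolated)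
Conditions: morpholine, n-BuLi, THF, −78 °C (lithium morpholide); then 1; then s-BuLi, −78 °C, 5 h; inverse addition to BrCl2C–CCl2Br, −78 → 0 °C; then H2O
Reagents that add atoms: 1,2-dibromo-1,1,2,2-tetrachloroethane, BrC(Cl)(Cl)C(Cl)(Cl)Br; lithium morpholide, [Li]N1CCOCC1; sec-butyllithium, CCC(C)[Li]
Why: Directed metalation: in-situ protection of the formyl group as the lithium α-morpholino alkoxide 2 shields C2 and lets s-BuLi deprotonate the remaining α-position C5 (3), electrophilic bromination of the furyllithium gives 4, and aqueous work-up expels the morpholine and lithium carried by 2–4 to leave aldehyde 5, whose only new atom is the bromine.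

**Step 2**
Reactants: 5 5-bromofuran-3-carbaldehyde
Product: 7 (R)-1-(5-bromofuran-3-yl)but-3-en-1-ol, via borinate ester 6 (not isolated)
Conditions: (+)-Ipc2BOMe (from (−)-α-pinene, 1.3 equiv), allylMgBr (1.2 equiv), Et2O, 0 °C → rt; then 5, −78 °C, 3 h; then 3 M NaOH, 30% H2O2, 0 °C → rt
Reagents that add atoms: allylmagnesium bromide, C=CC[Mg]Br; (+)-B-methoxydiisopinocampheylborane, COB([C@H]1C[C@H]2C[C@@H]([C@@H]1C)C2(C)C)[C@H]1C[C@H]2C[C@@H]([C@@H]1C)C2(C)C
Why: Brown asymmetric allylboration: the allylborane formed in the flask adds through a closed chair transition state to the Re face of the aldehyde (the antipodal, (+)-α-pinene-derived reagent gives S aryl carbinols), which sets the R carbinol centre, and oxidative work-up cleaves borinate 6, the only compound that carries the diisopinocampheylboryl unit.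

**Step 3**
Reactants: 7 (R)-1-(5-bromofuran-3-yl)but-3-en-1-ol; 8 (R)-2-methylbutanoic acid
Product: 10 (R)-1-(5-bromofuran-3-yl)but-3-en-1-yl (R)-2-methylbutanoate, via O-acylisourea 9 (not isolated)
Conditions: DCC (1.3 equiv), DMAP (10 mol%), CH2Cl2, 0 °C → rt
Reagents that add atoms: N,N'-dicyclohexylcarbodiimide, C(=NC1CCCCC1)=NC1CCCCC1
Why: Steglich esterification: DCC activates acid 8 as O-acylisourea 9 and then leaves as the urea while DMAP shuttles the acyl group to the alcohol, so the carbinol C–O bond is never broken (R retained) and the mild conditions leave the α-centre of the acid (R) unepimerised.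

**Step 4**
Reactants: 10 (R)-1-(5-bromofuran-3-yl)but-3-en-1-yl (R)-2-methylbutanoate
Product: 11 (R)-1-(5-bromofuran-3-yl)-4-methylpent-3-en-1-yl (R)-2-methylbutanoate
Conditions: 2-methyl-2-butene (large excess)/CH2Cl2, second-generation Grubbs catalyst RuCl2(=CHPh)(H2IMes)(PCy3) (5 mol%), 40 °C, sealed tube, 12 h
Reagents that add atoms: 2-methyl-2-butene, CC=C(C)C
Why: Olefin cross-metathesis: the monosubstituted alkene of 10 exchanges its CH2 terminus for the isopropylidene of 2-methyl-2-butene with loss of propene, the trisubstituted product is inert to further metathesis, and the bromofuran, ester and both stereocentres are untouched.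

**Step 5**
Reactants: 12 1,4-benzoquinone
Product: 14 2-bromobenzene-1,4-diol, via bromohydroxydienone 13 (not isolated)
Conditions: 48% aq. HBr (1.1 equiv), Et2O, 0 °C → rt
Reagents that add atoms: hydrogen bromide, Br
Why: Conjugate (1,4-) addition of HBr to the quinone gives dienone 13, which enolises at once to the aromatic bromohydroquinone, and this product is harder to oxidise than hydroquinone, so remaining quinone does not consume it.

**Step 6**
Reactants: 14 2-bromobenzene-1,4-diol
Product: 15 2-bromo-1,4-bis(tert-butyldimethylsilyloxy)benzene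
Conditions: TBSCl (2.5 equiv), imidazole (5 equiv), DMF, rt
Reagents that add atoms: tert-butyldimethylsilyl chloride, CC(C)(C)[Si](C)(C)Cl
Why: Imidazole-mediated silylation of both phenols installs fluoride-labile protecting groups that can later be removed without touching the ester, the alkene or the furan.

**Step 7**
Reactants: 15 2-bromo-1,4-bis(tert-butyldimethylsilyloxy)benzene
Product: 16 2-[2,5-bis(tert-butyldimethylsilyloxy)phenyl]-4,4,5,5-tetramethyl-1,3,2-dioxaborolane
Conditions: B2pin2 (1.2 equiv), PdCl2(dppf) (5 mol%), KOAc (3 equiv), 1,4-dioxane, 85 °C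
Reagents that add atoms: bis(pinacolato)diboron, CC1(C)OB(OC1(C)C)B1OC(C)(C)C(C)(C)O1
Why: Miyaura borylation: oxidative addition of the aryl bromide to zerovalent palladium, acetate-assisted transmetalation with B2pin2 and reductive elimination give the boronate, and KOAc is too weak a base to cleave the aryl silyl ethers or trigger biaryl homocoupling.

**Step 8**
Reactants: 11 (R)-1-(5-bromofuran-3-yl)-4-methylpent-3-en-1-yl (R)-2-methylbutanoate; 16 2-[2,5-bis(tert-butyldimethylsilyloxy)phenyl]-4,4,5,5-tetramethyl-1,3,2-dioxaborolane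
Product: 17 (R)-1-{5-[2,5-bis(tert-butyldimethylsilyloxy)phenyl]furan-3-yl}-4-methylpent-3-en-1-yl (R)-2-methylbutanoate
Conditions: Pd(OAc)2 (5 mol%), SPhos (10 mol%), K3PO4 (3 equiv), toluene/H2O 10:1, degassed, 60 °C
Reagents that add atoms: none
Why: Suzuki–Miyaura coupling: the C–Br bond of the 2-bromofuran adds readily to zerovalent palladium, the bulky electron-rich SPhos ligand promotes transmetalation and reductive elimination of the ortho-substituted boronate, and mild K3PO4 at 60 °C spares the ester and both stereocentres.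

**Step 9**
Reactants: 17 (R)-1-{5-[2,5-bis(tert-butyldimethylsilyloxy)phenyl]furan-3-yl}-4-methylpent-3-en-1-yl (R)-2-methylbutanoate
Product: 18 (R)-1-[5-(2,5-dihydroxyphenyl)furan-3-yl]-4-methylpent-3-en-1-yl (R)-2-methylbutanoate
Conditions: TBAF/AcOH (1:1, 3 equiv), degassed THF, 0 °C, argon
Reagents that add atoms: none
Why: Fluoride-mediated desilylation: fluoride attacks silicon and releases both phenols, while acetic acid buffering keeps the medium non-basic so that the ester is not cleaved and the hydroquinone is not air-oxidised.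

**Compound list**
1 | furan-3-carbaldehyde | O=Cc1ccoc1 | starting material
2 | lithium (furan-3-yl)(morpholin-4-yl)methanolate | [Li]OC(N1CCOCC1)c1ccoc1 | intermediate (not isolated)
3 | lithium (5-lithiofuran-3-yl)(morpholin-4-yl)methanolate | [Li]OC(N1CCOCC1)c1coc([Li])c1 | intermediate (not isolated)
4 | lithium (5-bromofuran-3-yl)(morpholin-4-yl)methanolate | [Li]OC(N1CCOCC1)c1coc(Br)c1 | intermediate (not isolated)
5 | 5-bromofuran-3-carbaldehyde | O=Cc1coc(Br)c1 | intermediate
6 | (R)-1-(5-bromofuran-3-yl)but-3-en-1-yl diisopinocampheylborinate (Ipc from (−)-α-pinene) | C[C@H]1[C@@H]2C[C@@H](C2(C)C)C[C@@H]1B(O[C@H](CC=C)c1coc(Br)c1)[C@H]1C[C@H]2C[C@@H]([C@@H]1C)C2(C)C | intermediate (not isolated)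
7 | (R)-1-(5-bromofuran-3-yl)but-3-en-1-ol | O[C@H](CC=C)c1coc(Br)c1 | intermediate
8 | (R)-2-methylbutanoic acid | CC[C@@H](C)C(=O)O | starting material
9 | O-[(R)-2-methylbutanoyl]-N,N'-dicyclohexylisourea | CC[C@@H](C)C(=O)OC(=NC1CCCCC1)NC1CCCCC1 | intermediate (not isolated)
10 | (R)-1-(5-bromofuran-3-yl)but-3-en-1-yl (R)-2-methylbutanoate | CC[C@@H](C)C(=O)O[C@H](CC=C)c1coc(Br)c1 | intermediate
11 | (R)-1-(5-bromofuran-3-yl)-4-methylpent-3-en-1-yl (R)-2-methylbutanoate | CC[C@@H](C)C(=O)O[C@H](CC=C(C)C)c1coc(Br)c1 | intermediate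
12 | 1,4-benzoquinone | O=C1C=CC(=O)C=C1 | starting material
13 | 6-bromo-4-hydroxycyclohexa-2,4-dien-1-one | O=C1C=CC(O)=CC1Br | intermediate (not isolated)
14 | 2-bromobenzene-1,4-diol | Oc1ccc(O)c(Br)c1 | intermediate
15 | 2-bromo-1,4-bis(tert-butyldimethylsilyloxy)benzene | CC(C)(C)[Si](C)(C)Oc1ccc(O[Si](C)(C)C(C)(C)C)c(Br)c1 | intermediate
16 | 2-[2,5-bis(tert-butyldimethylsilyloxy)phenyl]-4,4,5,5-tetramethyl-1,3,2-dioxaborolane | CC(C)(C)[Si](C)(C)Oc1ccc(O[Si](C)(C)C(C)(C)C)c(B2OC(C)(C)C(C)(C)O2)c1 | intermediate
17 | (R)-1-{5-[2,5-bis(tert-butyldimethylsilyloxy)phenyl]furan-3-yl}-4-methylpent-3-en-1-yl (R)-2-methylbutanoate | CC[C@@H](C)C(=O)O[C@H](CC=C(C)C)c1coc(-c2cc(O[Si](C)(C)C(C)(C)C)ccc2O[Si](C)(C)C(C)(C)C)c1 | intermediate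
18 | (R)-1-[5-(2,5-dihydroxyphenyl)furan-3-yl]-4-methylpent-3-en-1-yl (R)-2-methylbutanoate (CNP0144658.1) | CC[C@@H](C)C(=O)O[C@H](CC=C(C)C)c1coc(-c2cc(O)ccc2O)c1 | target

**Totals and risks**
Total step count: 9.
Longest linear sequence: 6 (steps 1, 2, 3, 4, 8, 9). The aryl branch (steps 5, 6, 7) joins at step 8.

Steps most likely to fail:

Step 1 (C5-selective bromination; long low-temperature lithiation, possible C2 metalation or halogen scrambling). The fallback sets out from 1 and comes back at 5. It replaces directed metalation by electrophilic aromatic substitution: 1 is complexed with excess AlCl3 (2.5 equiv, CH2Cl2, 0 °C) and treated with Br2 (1.05 equiv, 0 °C → rt). The complexed formyl group deactivates C2 and C4, so bromine enters at C5. This way makes no new compound (F0).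

Step 8 (hindered, electron-rich ortho-silyloxy boronate prone to protodeboronation; aqueous base may partly cleave aryl silyl ethers). The fallback sets out from 15, with 11 as partner, and comes back at 17. It is a base-free Negishi coupling: 15 is treated with n-BuLi (THF, −78 °C, 15 min, kept cold to avoid silyl migration from O to C) to give [2,5-bis(tert-butyldimethylsilyloxy)phenyl]lithium F1. Transmetalation with ZnCl2 at −78 °C gives [2,5-bis(tert-butyldimethylsilyloxy)phenyl]zinc chloride F2. F2 is coupled with 11 under Pd2(dba)3/SPhos (zerovalent palladium, THF, rt → 40 °C) to give 17.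

Step 9 (the free hydroquinone oxidises in air, especially if the medium turns basic, and is hard to purify). The fallback sets out from 17 and comes back at 18. It is a redox detour through the quinone: 17 is desilylated with Et3N·3HF in MeCN, and the crude product is oxidised without exclusion of air by Ag2O (Et2O, MgSO4, rt). This gives (R)-1-[5-(3,6-dioxocyclohexa-1,4-dien-1-yl)furan-3-yl]-4-methylpent-3-en-1-yl (R)-2-methylbutanoate F3, which is stable to chromatography. F3 is reduced with aqueous Na2S2O4 (EtOAc/H2O, rt, 10 min) to 18, which is isolated under argon.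

**Further compounds**
F0 | step 1 | none | none
F1 | step 8 | [2,5-bis(tert-butyldimethylsilyloxy)phenyl]lithium | [Li]c1cc(O[Si](C)(C)C(C)(C)C)ccc1O[Si](C)(C)C(C)(C)C
F2 | step 8 | [2,5-bis(tert-butyldimethylsilyloxy)phenyl]zinc chloride | Cl[Zn]c1cc(O[Si](C)(C)C(C)(C)C)ccc1O[Si](C)(C)C(C)(C)C
F3 | step 9 | (R)-1-[5-(3,6-dioxocyclohexa-1,4-dien-1-yl)furan-3-yl]-4-methylpent-3-en-1-yl (R)-2-methylbutanoate | CC[C@@H](C)C(=O)O[C@H](CC=C(C)C)c1coc(C2=CC(=O)C=CC2=O)c1
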